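Time is the one setting that differs between Friday's, Sunday's and Wednesday's, which share a recipe and are read at 48 h, 72 h and 120 h.

all flasks: gas phase 30 mM (held)

| run | starting material | protic impurity | remark | time |
|---|---|---|---|---|
| amber | 0.14 M | 2 mM | run made earlier |  |
| red | 0.22 M | 2 mM | run made earlier |  |
| ochre | 0.10 M | 1 mM | run made earlier |  |
| Friday's | 0.10 M | 2.00 mM |  | 48 h |
| Sunday's | 0.10 M | 2.00 mM |  | 72 h |
| Wednesday's | 0.10 M | 2.00 mM |  | 120 h |

| run | time / h | target / % |
|---|---|---|
| amber | 2.50 | 2.9 |
| amber | 8.00 | 10.4 |
| amber | 15.0 | 17.4 |
| amber | 20.0 | 21.7 |
| amber | 30.0 | 28.7 |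
| amber | 40.0 | 34.2 |
| amber | 48.0 | 36.2 |
| red | 2.50 | 1.7 |
| red | 8.00 | 6.6 |
| red | 15.0 | 12.0 |
| red | 20.0 | 15.3 |
| red | 30.0 | 21.6 |
| red | 40.0 | 25.8 |
| red | 48.0 | 29.2 |
| ochre | 4.00 | 6.7 |
| ochre | 12.0 | 19.0 |
| ochre | 25.0 | 31.9 |
| ochre | 40.0 | 38.7 |
| ochre | 48.0 | 39.2 |

(readings scatter by 0.3 percentage points)

- the analysis behind the earlier runs scatters by 0.3 percentage points, standard deviation
- at the start none of the gas phase is in solution

1. which of the two there is more of at the end, Friday's (target / over-reacted product)
2. which of the two there is more of at the end, Sunday's (target / over-reacted product)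
3. which of the two there is more of at the end, Wednesday's (target / over-reacted product)
4. final target, as a percentage of the starting material charged, in Friday's
5. final target, as a percentage of the starting material charged, in Sunday's
6. final target, as a percentage of the starting material charged, in Wednesday's

How fast does anything happen? Turn your target readings into concentrations. Between 2.50 h and 8.00 h the amber run gains target at 1.91 mM h⁻¹ and the red run at 1.96 mM h⁻¹, about the same, although the charges are 0.14 M and 0.22 M. So gas entering the solution looks like the rate-limiting step, and I freeze it. Call the mean of these two readings, 1.93 mM h⁻¹, the gas income: gas taken up per hour, held steady. I assume one gas per step, so target holds one gas and over-reacted product two.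

Can the income pay for the whole charge by Wednesday's? Taking it through both steps costs 200 mM, which takes 103 h, less than 120 h. So I expect Wednesday's target close to zero.

When do the two products cross? Equal amounts cost three gas per pair. The ochre run, with the same starting material charge, flattens at a reading of 39.2%. If the crossing lies near that height, it comes at 60.8 h, later than Friday's and earlier than Sunday's. So I expect target ahead on Friday's, near that reading, and over-reacted product ahead on Sunday's. For Sunday's I give no number.

The forecast says target, over-reacted product and over-reacted product, with 38%, 26% and 2% target, and it finds that the fall of the net rate suggests “starting material suppresses over-reaction by out-competing target on the catalyst”.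

The flask gives target, over-reacted product and over-reacted product, with 38.8%, 31.1% and 0.00986% target.

    dissolved gas + target → over-reaction product (k = 0.0310 M⁻¹ min⁻¹)
    dissolved gas → decomposed reagent (k = 6.90 × 10⁻⁴ min⁻¹)
    starting material + dissolved gas → target (k = 0.840 M⁻¹ min⁻¹)
    gas phase ⇌ dissolved gas, rate k4*(csat - [dissolved gas]) (kL = 0.00110 min⁻¹)
    dissolved gas + target → over-reacted product (k = 0.690 M⁻¹ min⁻¹)
    starting material + protic impurity → quenched substrate (k = 0.120 M⁻¹ min⁻¹)

In Wednesday's, the path to target had done half of its turnover up to 120 h by 32.5 h, and the path from target to over-reacted product by 68.5 h. In Wednesday's, target and over-reacted product stood level at 36.7% and 37.4% after 60.0 h, and at 120 h starting material is at 0%. Reckoned with the income held at 1.93 mM h⁻¹, those 120 h come to 232 mM, more than Wednesday's reckoned cost of 200 mM. The same flask as Wednesday's with 0.17 M of starting material has a reckoned cost of 340 mM, more than that sum, and at 120 h it still holds 14.4% starting material and 31.9% target.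

(Readings and results were computed with made-up constants; scatter was added.)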